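| flask | L | G | remark | time |
|---|---|---|---|---|
| Tuesday's | 0.025 M | 19 mM (held) | run made earlier |  |
| Friday's | 0.038 M | 19 mM (held) | run made earlier |  |
| flask | 0.050 M | 19 mM (held) |  | 6.0 h |

| run | time / h | X / % | L / % |
|---|---|---|---|
| Tuesday's | 0.833 | 10.3 | 77.4 |
| Tuesday's | 1.50 | 27.0 | 58.5 |
| Tuesday's | 2.50 | 52.7 | 31.9 |
| Tuesday's | 3.00 | 65.7 | 20.6 |
| Tuesday's | 4.00 | 90.0 | 0.5 |
| Tuesday's | 5.00 | 96.0 | 0.5 |
| Friday's | 0.333 | 0.1 | 94.1 |
| Friday's | 1.00 | 9.3 | 82.3 |
| Friday's | 1.50 | 18.3 | 73.1 |
| Friday's | 2.50 | 34.4 | 56.6 |
| Friday's | 4.00 | 59.7 | 30.2 |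
| Friday's | 5.00 | 76.6 | 12.6 |

(scatter of a reading: 0.5 percentage points)

* how much X there is at 6.0 h, in percent of the L charged
* concentration of D in solution at 6.0 h, in percent of saturation

- solid, in amounts per volume of the solution: L
- what was read earlier has a scatter of 0.5 percentage points, one standard deviation
- at the start none of G is in solution
- at the start none of L is in solution
- D is what G becomes in solution

The pitfall in Tuesday's and Friday's runs is to lay them over each other as one curve in percent, since both hold G alike and both rise steadily after a short lag while L lasts, yet X gains 0.256 /h of the charge per hour on Tuesday and 0.168 /h on Friday. These paces, as read, differ by a factor of 1.52, about the same as the ratio of the charges taken the other way round, 1.52, so with G held alike I read the amount turned per hour as independent of the charge, that is, zero-order in L.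

I therefore carry the charge pace, the fraction of a charge turned into X per hour, which for the new flask is Friday's pace times Friday's charge over the flask's charge, 0.128 /h. Its inverse is roughly how long a charge lasts, and this is why the two runs end apart: Tuesday's 3.91 h is shorter than its last time, so L reads 0.5% and X 96.0%, while Friday's 5.94 h is longer than its last time, so L still reads 12.6% and X 76.6%.

The new flask's 7.82 h is longer than the asked 6.0 h, so I keep the steady rise, and with Friday's lag of 0.447 h I reckon X at 71.0%. The readings hold no D, so I reckon none for it. The forecast gives 71% of X and D at 80% of saturation, holding that “dissolution is zero-order while solid remains”.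

The flask gives 71.3% of X, with D at 82.2% of saturation.

    G ⇌ D, rate k1*(csat - [D]) (kL = 5.30 × 10⁻⁴ /s)
    E + D → X (k = 0.0380 /M/s)
    E ⇌ Z (K = 0.400, k = 1.70 × 10⁻⁵ /s)
    L ⇌ E, rate k4*(cs4 - [E]) while solid is left; crystals form when [E] > cs4 (solubility = 23.0 mM, k = 9.20 × 10⁻⁵ /s)
    2 E → J (k = 0.00150 /M/s)

The neighbour flask, the same charge read at 1.5 h, holds 13.4% of X, where the charge pace gives 13.5%. The flask is not at rest at 6.00 h, for L still stands at 20.2% of the charge, about 1.58 h more at the charge pace. By 60.0 h L stands at 0%, E has gone from 6.02% to 0%, D has climbed from 0.0156 M to 0.0190 M, and X has reached 98.5%, while J, counted as two, has moved from 1.12% to 1.47%.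

(The numbers in the tables are calculated with constants of no real substance.)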